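## Retrosynthetic overview

1. Target ⇐ its 7,4'-diacetate by neutral deacetylation. No ring is built: rings A, B and C, with C2 already (S), come intact from (2S)-naringenin.
2. C8–C1'' bond ⇐ 8-bromo-6-prenyl flavanone + 2-[(2S)-oxiran-2-yl]propan-2-ol, by nickel-catalysed reductive arylation at the epoxide CH2 (the carbinol centre is not touched). The epoxide ⇐ methyl (S)-glycidate + 2 MeMgCl.
3. 6-Prenyl ⇐ 6-allyl by cross-metathesis with 2-methyl-2-butene; 8-Br ⇐ bromination of the only free ring A position.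
4. Key step: the C6–C bond ⇐ europium-catalysed [3,3] aromatic Claisen rearrangement of the 5-O-allyl ether. It can deliver only to C6 and so fixes the whole ring A substitution pattern.
5. 5-O-Allyl ether ⇐ Mitsunobu allylation of 7,4'-di-O-acetyl-(2S)-naringenin ⇐ (2S)-naringenin.

Assumption: (2S)-naringenin 1 is bought in high enantiomeric purity (natural material; a partly racemised lot would be recrystallised first).

## Route

**Step 1**
Reactants: 1 (2S)-naringenin
Product: 2 (2S)-7,4'-di-O-acetylnaringenin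
Conditions: Ac2O (2.1 equiv), pyridine, 0 °C to rt
Reagents that add atoms: acetic anhydride, CC(=O)OC(C)=O
Why: Selective O-acylation: the 7- and 4'-hydroxyls react, while the 5-OH is hydrogen-bonded to the C4 carbonyl and stays free; C2 is not involved.

**Step 2**
Reactants: 2 (2S)-7,4'-di-O-acetylnaringenin
Product: 3 (2S)-5-O-allyl-7,4'-di-O-acetylnaringenin
Conditions: allyl alcohol (1.5 equiv), PPh3 (1.5 equiv), DIAD (1.5 equiv), THF, 0 °C to rt
Reagents that add atoms: allyl alcohol, C=CCO
Why: Mitsunobu etherification alkylates the only free phenol without added base, so the flavanone does not open to the chalcone and C2 stays (S).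

**Step 3**
Reactants: 3 (2S)-5-O-allyl-7,4'-di-O-acetylnaringenin
Product: 5 (2S)-6-allyl-7,4'-di-O-acetylnaringenin, via ortho-dienone 4 (not isolated)
Conditions: Eu(fod)3 [Eu(C10H10F7O2)3] (10 mol %), toluene, 90 °C
Reagents that add atoms: none
Why: Aromatic Claisen [3,3] sigmatropic rearrangement, accelerated by chelation of trivalent europium between the C4 carbonyl and O5; C6 is the only ortho position of O5, and the dienone tautomerises to the 5-hydroxy-6-allyl arene.

**Step 4**
Reactants: 5 (2S)-6-allyl-7,4'-di-O-acetylnaringenin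
Product: 6 (2S)-6-allyl-8-bromo-7,4'-di-O-acetylnaringenin
Conditions: NBS (1.05 equiv), MeCN, −20 to 0 °C, dark
Reagents that add atoms: N-bromosuccinimide, O=C1CCC(=O)N1Br
Why: Electrophilic aromatic bromination: C8 is the last free ring A carbon and is para to the free 5-OH, so it reacts faster than the monosubstituted alkene or the acetoxyphenyl ring.

**Step 5**
Reactants: 6 (2S)-6-allyl-8-bromo-7,4'-di-O-acetylnaringenin
Product: 7 (2S)-8-bromo-6-prenyl-7,4'-di-O-acetylnaringenin
Conditions: 2-methyl-2-butene (30 equiv), second-generation Grubbs catalyst RuCl2(=CHPh)(PCy3)(H2IMes) (5 mol %), CH2Cl2, 40 °C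
Reagents that add atoms: 2-methyl-2-butene, CC=C(C)C
Why: Olefin cross-metathesis swaps the terminal CH2 for an isopropylidene group with loss of propene, and tolerates the aryl bromide, acetates and phenol.

**Step 6**
Reactants: 8 methyl (S)-glycidate
Product: 9 2-[(2S)-oxiran-2-yl]propan-2-ol
Conditions: MeMgCl (2.2 equiv), THF, −78 to −30 °C; aq NH4Cl; careful concentration (volatile)
Reagents that add atoms: methylmagnesium chloride, C[Mg]Cl
Why: Double Grignard addition to the ester is faster than epoxide opening at low temperature; the stereocentre is not a reacting site, so (S) is retained.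

**Step 7**
Reactants: 7 (2S)-8-bromo-6-prenyl-7,4'-di-O-acetylnaringenin; 9 2-[(2S)-oxiran-2-yl]propan-2-ol (1.5 equiv)
Product: 11 7,4'-di-O-acetyl derivative of the target, via iodohydrin 10 (not isolated)
Conditions: NiCl2·DME (10 mol %), 2,2'-bipyridine (10 mol %), NaI (25 mol %), Et3N·HCl (1.0 equiv), Zn dust (2 equiv), DMPU, rt
Reagents that add atoms: none
Why: Nickel-catalysed reductive cross-electrophile coupling: iodide opens the epoxide at the unhindered CH2 to the iodohydrin, whose primary radical is captured by the aryl-nickel species; the C–O stereocentre is never broken, so the (S)-epoxide gives the (2S)-diol side chain, and ketone, acetates and alkene are tolerated.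

**Step 8**
Reactants: 11 7,4'-di-O-acetyl derivative of the target
Product: 12 target
Conditions: NH4OAc (10 equiv), MeOH/H2O 4:1, rt
Reagents that add atoms: none
Why: Near-neutral chemoselective cleavage of the two aryl acetates avoids both base-induced ring opening to the chalcone (C2 epimerisation) and acid-induced cyclisation of the prenyl or diol chains onto the phenols.

## Compound list

1 | (2S)-naringenin; (2S)-5,7-dihydroxy-2-(4-hydroxyphenyl)chroman-4-one | O=C1C[C@@H](c2ccc(O)cc2)Oc2cc(O)cc(O)c21 | starting material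
2 | (2S)-7-acetoxy-2-(4-acetoxyphenyl)-5-hydroxychroman-4-one | O=C1C[C@@H](c2ccc(OC(C)=O)cc2)Oc2cc(OC(C)=O)cc(O)c21 | intermediate
3 | (2S)-7-acetoxy-2-(4-acetoxyphenyl)-5-(allyloxy)chroman-4-one | O=C1C[C@@H](c2ccc(OC(C)=O)cc2)Oc2cc(OC(C)=O)cc(OCC=C)c21 | intermediate
4 | ortho-dienone: (2S)-7-acetoxy-2-(4-acetoxyphenyl)-6-allyl-2,3-dihydro-6H-chromene-4,5-dione (C6 sp3, bearing H and allyl; C6 configuration undefined) | O=C1C[C@@H](c2ccc(OC(C)=O)cc2)OC2=C1C(=O)C(CC=C)C(OC(C)=O)=C2 | intermediate (not isolated)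
5 | (2S)-7-acetoxy-2-(4-acetoxyphenyl)-6-allyl-5-hydroxychroman-4-one | C=CCc1c(OC(C)=O)cc2c(c1O)C(=O)C[C@@H](c1ccc(OC(C)=O)cc1)O2 | intermediate
6 | (2S)-7-acetoxy-2-(4-acetoxyphenyl)-6-allyl-8-bromo-5-hydroxychroman-4-one | C=CCc1c(OC(C)=O)c(Br)c2c(c1O)C(=O)C[C@@H](c1ccc(OC(C)=O)cc1)O2 | intermediate
7 | (2S)-7-acetoxy-2-(4-acetoxyphenyl)-8-bromo-5-hydroxy-6-(3-methylbut-2-enyl)chroman-4-one | CC(C)=CCc1c(OC(C)=O)c(Br)c2c(c1O)C(=O)C[C@@H](c1ccc(OC(C)=O)cc1)O2 | intermediate
8 | methyl (2S)-oxirane-2-carboxylate (methyl (S)-glycidate) | COC(=O)[C@@H]1CO1 | starting material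
9 | 2-[(2S)-oxiran-2-yl]propan-2-ol | CC(C)(O)[C@@H]1CO1 | intermediate
10 | (2R)-1-iodo-3-methylbutane-2,3-diol | CC(C)(O)[C@@H](O)CI | intermediate (not isolated)
11 | (2S)-7-acetoxy-2-(4-acetoxyphenyl)-8-[(2S)-2,3-dihydroxy-3-methylbutyl]-5-hydroxy-6-(3-methylbut-2-enyl)chroman-4-one | CC(C)=CCc1c(OC(C)=O)c(C[C@H](O)C(C)(C)O)c2c(c1O)C(=O)C[C@@H](c1ccc(OC(C)=O)cc1)O2 | intermediate
12 | (2S)-8-[(2S)-2,3-dihydroxy-3-methylbutyl]-5,7-dihydroxy-2-(4-hydroxyphenyl)-6-(3-methylbut-2-enyl)chroman-4-one | CC(C)=CCc1c(O)c(C[C@H](O)C(C)(C)O)c2c(c1O)C(=O)C[C@@H](c1ccc(O)cc1)O2 | target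

## Step count

Total: 8 steps. Longest linear sequence: 7 steps (steps 1, 2, 3, 4, 5, 7, 8); step 6 is the one-step side branch.

## Steps most likely to fail, with fallbacks

**Step 7 (nickel coupling).** The aryl bromide is flanked on both sides, so oxidative addition and radical capture may be slow and hydrodebromination may win. The fallback sets out from 7 and returns at 11. Iodohydrin 10 is made deliberately (9, NaI, AcOH, THF) and isolated, then protected with 2,2-dimethoxypropane and PPTS as (4R)-4-(iodomethyl)-2,2,5,5-tetramethyl-1,3-dioxolane F1. F1 is joined to 7 under light-driven dual catalysis, in which a silyl radical abstracts the iodine and no metal reductant or free β-hydroxyl is present: [Ir(dF(CF3)ppy)2(dtbbpy)]PF6 (1 mol %), NiCl2·DME (5 mol %), 4,4'-di-tert-butyl-2,2'-bipyridine, (Me3Si)3SiH, Na2CO3, DME, blue LED, rt. This gives (2S)-7-acetoxy-2-(4-acetoxyphenyl)-5-hydroxy-6-(3-methylbut-2-enyl)-8-{[(4S)-2,2,5,5-tetramethyl-1,3-dioxolan-4-yl]methyl}chroman-4-one F2. Mild hydrolysis of the acetonide (PPTS, MeOH/H2O, 40 °C) then gives 11.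

**Step 4 (bromination).** With the 5-OH free and an ortho-allyl group present, bromo-etherification of the alkene could compete with ring bromination. The fallback sets out from 3 and returns at 6, by brominating before the rearrangement, when there is no free phenol next to an alkene. NBS in DMF at 0 °C to rt on 3 attacks C8, which is para to the 5-alkoxy group and less hindered than C6, to give (2S)-7-acetoxy-2-(4-acetoxyphenyl)-5-(allyloxy)-8-bromochroman-4-one F3. The same Eu(fod)3 Claisen rearrangement (toluene, 90 °C) then passes through the 8-bromo ortho-dienone F4 (not isolated) and delivers 6.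

**Step 6 (Grignard on the glycidate).** Halide or Grignard opening of the epoxide and loss of the small, volatile, water-soluble product are the risks. The fallback sets out from 8 and returns at 10, bypassing 9. The epoxide is opened first at C3 (NaI, AcOH, THF, 0 °C) to methyl (2R)-2-hydroxy-3-iodopropanoate F5. MeMgCl (3.3 equiv, THF, −78 to −30 °C, cold NH4Cl quench) then converts the ester into the tertiary alcohol, giving the non-volatile iodohydrin 10. Isolated 10 enters step 7 in place of 9, and any 10 that closes back to 9 is equally usable there.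

## Further compounds

F1 | step 7 | (4R)-4-(iodomethyl)-2,2,5,5-tetramethyl-1,3-dioxolane | IC[C@H](OC(C)(C)O1)C1(C)C
F2 | step 7 | (2S)-7-acetoxy-2-(4-acetoxyphenyl)-5-hydroxy-6-(3-methylbut-2-enyl)-8-{[(4S)-2,2,5,5-tetramethyl-1,3-dioxolan-4-yl]methyl}chroman-4-one | CC(C)=CCc1c(OC(C)=O)c(C[C@H](OC(C)(C)O3)C3(C)C)c2c(c1O)C(=O)C[C@@H](c1ccc(OC(C)=O)cc1)O2
F3 | step 4 | (2S)-7-acetoxy-2-(4-acetoxyphenyl)-5-(allyloxy)-8-bromochroman-4-one | O=C1C[C@@H](c2ccc(OC(C)=O)cc2)Oc2c(Br)c(OC(C)=O)cc(OCC=C)c21
F4 | step 4 | (2S)-7-acetoxy-2-(4-acetoxyphenyl)-6-allyl-8-bromo-2,3-dihydro-6H-chromene-4,5-dione (ortho-dienone, not isolated) | O=C1C[C@@H](c2ccc(OC(C)=O)cc2)OC2=C1C(=O)C(CC=C)C(OC(C)=O)=C2Br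
F5 | step 6 | methyl (2R)-2-hydroxy-3-iodopropanoate | IC[C@H](O)C(=O)OC
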